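Everything rests on cutting the C3–C4 bond of the pyranone ring (ring C). In ring B the 2′-hydroxyl sits ortho to C1′, so C3 can be released as the exocyclic carbon of an ortho-quinone methide, and C4 is the formyl carbon of a ring-A salicylaldehyde ether. In one operation a chiral triazolylidene converts that formyl group into an acyl anion that adds to the quinone methide, which forms C3–C4, closes ring C and sets C3 as R from a racemic precursor. That precursor is a 2′-hydroxybenzylic p-tolyl sulfone linked through C2–O1 to a 4-silyloxybenzaldehyde; O7 and O4′ are silylated and O2′ is free.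

Key step: step 10

Remark on the chemistry: O7 is carried as a triisopropylsilyl (TIPS) ether and O4′ as a tert-butyldimethylsilyl (TBS) ether, because a silyl ether para to a formyl group is the most base-labile site of the cyclisation precursor; both leave together at the end.
Remark on the chemistry: the antipode of the triazolium salt that leads to the 3R product is assumed to be identified in a first run with both antipodes, both being available from cis-1-amino-2-indanol.
Remark on naming: geranyl stands for (2E)-3,7-dimethylocta-2,6-dien-1-yl throughout.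

Step 1
Reactants: 1 2,4-dihydroxybenzaldehyde
Product: 2 2-hydroxy-4-(triisopropylsilyloxy)benzaldehyde
Conditions: TIPSCl (1.05 equiv), imidazole (2.2 equiv), CH2Cl2, 0 °C → rt
Reagents that add atoms: triisopropylsilyl chloride, CC(C)[Si](Cl)(C(C)C)C(C)C
Why: Regioselective silyl ether formation should occur at the 4-hydroxyl, since the 2-hydroxyl is held in a hydrogen bond to the formyl group and is the less acidic and less accessible phenol.

Step 2
Reactants: 2 2-hydroxy-4-(triisopropylsilyloxy)benzaldehyde, 3 prop-2-en-1-ol (allyl alcohol)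
Product: 4 2-(prop-2-en-1-yloxy)-4-(triisopropylsilyloxy)benzaldehyde
Conditions: PPh3 (1.3 equiv), DIAD (1.3 equiv), THF, 0 °C → rt
Reagents that add atoms: none
Why: Mitsunobu etherification of the acidic salicylaldehyde phenol with a primary alcohol runs under neutral conditions, so no phenoxide is present that could strip or shuffle the activated 4-silyloxy group.

Step 3
Reactants: 4 2-(prop-2-en-1-yloxy)-4-(triisopropylsilyloxy)benzaldehyde
Product: 5 2-[2-(prop-2-en-1-yloxy)-4-(triisopropylsilyloxy)phenyl]-1,3-dioxolane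
Conditions: TMSOCH2CH2OTMS (1.5 equiv), TMSOTf (5 mol%), CH2Cl2, −78 → −20 °C; pyridine quench
Reagents that add atoms: 1,2-bis(trimethylsilyloxy)ethane, C[Si](C)(C)OCCO[Si](C)(C)C
Why: Noyori acetalisation masks the aromatic aldehyde at low temperature without touching the aryl silyl ether or the allyl ether.

Step 4
Reactants: 5 2-[2-(prop-2-en-1-yloxy)-4-(triisopropylsilyloxy)phenyl]-1,3-dioxolane
Product: 7 2-[2-(1,3-dioxolan-2-yl)-5-(triisopropylsilyloxy)phenoxy]acetaldehyde, via vicinal diol 6 (not isolated)
Conditions: OsO4 (2 mol%), NaIO4 (3 equiv), 2,6-lutidine (2 equiv), dioxane–H2O 3:1, rt; dried by azeotrope and used at once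
Reagents that add atoms: osmium tetroxide, O=[Os](=O)(=O)=O; sodium periodate (terminal oxidant that reloads osmium with oxygen), [Na+].[O-][I](=O)(=O)=O
Why: Lemieux–Johnson cleavage (catalytic dihydroxylation, then periodate glycol cleavage) converts the only alkene of this fragment into the aryloxyacetaldehyde, and the lutidine buffer protects the acid-labile aryl acetal.

Step 5
Reactants: 8 4,6-dibromoresorcinol
Product: 9 1,5-dibromo-2,4-bis(tert-butyldimethylsilyloxy)benzene
Conditions: TBSCl (2.3 equiv), imidazole (4.6 equiv), DMF, rt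
Reagents that add atoms: tert-butyldimethylsilyl chloride, CC(C)(C)[Si](C)(C)Cl
Why: Imidazole-promoted silylation caps both equivalent phenols, and keeping the two oxygens identical means that the first metalation has no regiochemical choice to make.

Step 6
Reactants: 9 1,5-dibromo-2,4-bis(tert-butyldimethylsilyloxy)benzene, 10 geranyl bromide
Product: 13 1-bromo-2,4-bis(tert-butyldimethylsilyloxy)-5-geranylbenzene, via aryllithium 11 (not isolated), via arylcopper 12 (not isolated)
Conditions: n-BuLi (1.0 equiv), Et2O, −78 °C; CuBr·SMe2 (1.0 equiv), −78 → −40 °C; 10 (1.1 equiv), −78 → 0 °C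
Reagents that add atoms: none
Why: Bromine–lithium exchange should stop after one bromine because the lithiated ring resists a second exchange, and the derived arylcopper substitutes the primary allylic bromide at its unhindered α-carbon (SN2-type allylic substitution, E geometry kept), while ether and −78 °C hold back the O→C silyl shift of the ortho-silyloxy aryllithium.

Step 7
Reactants: 13 1-bromo-2,4-bis(tert-butyldimethylsilyloxy)-5-geranylbenzene
Product: 14 2-bromo-5-(tert-butyldimethylsilyloxy)-4-geranylphenol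
Conditions: K2CO3 (1.1 equiv), MeOH–THF 1:1, 0 °C, stopped when 13 is consumed; NH4Cl
Reagents that add atoms: none
Why: Base-mediated methanolysis of aryl silyl ethers is faster the better the phenoxide leaving group, so the ether ortho to bromine (the more acidic phenol) should be cleaved in preference to the one ortho to the alkyl chain, and the phenoxide formed slows a second cleavage.

Step 8
Reactants: 14 2-bromo-5-(tert-butyldimethylsilyloxy)-4-geranylphenol, 7 2-[2-(1,3-dioxolan-2-yl)-5-(triisopropylsilyloxy)phenoxy]acetaldehyde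
Product: 16 rac-5-(tert-butyldimethylsilyloxy)-2-{2-[2-(1,3-dioxolan-2-yl)-5-(triisopropylsilyloxy)phenoxy]-1-hydroxyethyl}-4-geranylphenol, via dilithiated phenoxide 15 (not isolated)
Conditions: t-BuLi (3.1 equiv), THF–Et2O, −78 °C; 7 (1.2 equiv), −78 → −40 °C; NH4Cl; filtered through Et3N-washed silica
Reagents that add atoms: none
Why: Deprotonation of the phenol and bromine–lithium exchange give an ortho-lithiated phenoxide, a known kind of dianion, which undergoes 1,2-addition to the aliphatic aldehyde while the aromatic formyl group is hidden as the acetal; the carbinol centre is formed racemic, which is intended.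

Step 9
Reactants: 16 rac-5-(tert-butyldimethylsilyloxy)-2-{2-[2-(1,3-dioxolan-2-yl)-5-(triisopropylsilyloxy)phenoxy]-1-hydroxyethyl}-4-geranylphenol
Product: 18 rac-2-{2-[4-(tert-butyldimethylsilyloxy)-5-geranyl-2-hydroxyphenyl]-2-(4-methylbenzenesulfonyl)ethoxy}-4-(triisopropylsilyloxy)benzaldehyde, via acetal sulfone 17 (not isolated)
Conditions: p-TolSO2H (2.5 equiv, freshly liberated from its sodium salt), CH2Cl2, argon, 0 °C → rt; then THF–H2O, rt; pH 7 buffer work-up
Reagents that add atoms: p-toluenesulfinic acid, Cc1ccc(cc1)S(=O)O; water, O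
Why: Acid-mediated substitution of an ortho-hydroxybenzylic alcohol by a sulfinic acid (ionisation to the protonated quinone methide, then S-attack of sulfinate) is the standard entry to 2-(1-sulfonylalkyl)phenols, the same weak acid with water opens the electron-rich aryl acetal, and the silyl cap on O4′ blocks acid-induced chroman formation with the geranyl chain.

Step 10
Reactants: 18 rac-2-{2-[4-(tert-butyldimethylsilyloxy)-5-geranyl-2-hydroxyphenyl]-2-(4-methylbenzenesulfonyl)ethoxy}-4-(triisopropylsilyloxy)benzaldehyde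
Product: 20 (3R)-3-[4-(tert-butyldimethylsilyloxy)-5-geranyl-2-hydroxyphenyl]-7-(triisopropylsilyloxy)-2,3-dihydro-4H-chromen-4-one, via ortho-quinone methide 19 (not isolated)
Conditions: aminoindanol-derived N-pentafluorophenyl triazolium tetrafluoroborate (20 mol%, antipode giving 3R), K2CO3 (1.5 equiv, milled), 4 Å MS, CH2Cl2–toluene 1:1, argon, −20 → 0 °C; AcOH quench at 0 °C
Reagents that add atoms: none
Why: Proposed new method: carbonate deprotonates the 2′-phenol of 18 and the phenoxide expels p-toluenesulfinate to give ortho-quinone methide 19, which erases the racemic benzylic centre, while the triazolylidene adds to the formyl group to give the Breslow intermediate, whose nucleophilic carbon (the future C4) attacks the methide carbon (the future C3); rearomatisation of ring B makes this addition irreversible, and collapse of the resulting alkoxide releases the ketone and the carbene. The closest known reactions are the intermolecular carbene-catalysed hydroacylation of ortho-quinone methides generated in situ from such sulfones and the enantioselective intramolecular Stetter reaction of salicylaldehyde ethers to 3-substituted chroman-4-ones; the new element is their intramolecular, enantioselective combination. Ring C closes in a 6-exo-trig mode, the C1′=C3 double bond lying outside the new ring. The C3 stereocentre is set in the C–C bond-forming step under catalyst control, the aminoindanol-derived carbene shielding one face of the planar quinone methide, so both enantiomers of 18 converge on one product. The step needs face selectivity at C3 and preference for acyl-anion attack over benzoin coupling, quinone-methide oligomerisation or tautomerisation to the enol ether; the two-atom O1–C2 tether (only the methide carbon is within reach), the silyl cap on O4′ (only the 2′-phenoxide can trigger) and slow release of 19 by a heterogeneous base should secure this. Weak base, low temperature and the acetic acid quench protect the acidic C3–H of 20 from epimerisation.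

Step 11
Reactants: 20 (3R)-3-[4-(tert-butyldimethylsilyloxy)-5-geranyl-2-hydroxyphenyl]-7-(triisopropylsilyloxy)-2,3-dihydro-4H-chromen-4-one
Product: 21 (3R)-3-(5-geranyl-2,4-dihydroxyphenyl)-7-hydroxy-2,3-dihydro-4H-chromen-4-one (CNP0142504.1)
Conditions: TBAF (3 equiv), AcOH (4 equiv), THF, 0 °C → rt
Reagents that add atoms: none
Why: Fluoride-induced cleavage of aryl silyl ethers buffered with acetic acid keeps every phenol protonated, so the enolisable C3–H next to the ketone never meets base and the 3R configuration should be retained.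

Compound list
1 | 2,4-dihydroxybenzaldehyde | O=Cc1ccc(O)cc1O | starting material
2 | 2-hydroxy-4-(triisopropylsilyloxy)benzaldehyde | O=Cc1ccc(O[Si](C(C)C)(C(C)C)C(C)C)cc1O | intermediate
3 | prop-2-en-1-ol (allyl alcohol) | C=CCO | starting material
4 | 2-(prop-2-en-1-yloxy)-4-(triisopropylsilyloxy)benzaldehyde | O=Cc1ccc(O[Si](C(C)C)(C(C)C)C(C)C)cc1OCC=C | intermediate
5 | 2-[2-(prop-2-en-1-yloxy)-4-(triisopropylsilyloxy)phenyl]-1,3-dioxolane | C=CCOc1cc(O[Si](C(C)C)(C(C)C)C(C)C)ccc1C2OCCO2 | intermediate
6 | rac-3-[2-(1,3-dioxolan-2-yl)-5-(triisopropylsilyloxy)phenoxy]propane-1,2-diol (not isolated) | OCC(O)COc1cc(O[Si](C(C)C)(C(C)C)C(C)C)ccc1C2OCCO2 | intermediate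
7 | 2-[2-(1,3-dioxolan-2-yl)-5-(triisopropylsilyloxy)phenoxy]acetaldehyde | O=CCOc1cc(O[Si](C(C)C)(C(C)C)C(C)C)ccc1C2OCCO2 | intermediate
8 | 4,6-dibromoresorcinol | Oc1cc(O)c(Br)cc1Br | starting material
9 | 1,5-dibromo-2,4-bis(tert-butyldimethylsilyloxy)benzene | Brc1cc(Br)c(O[Si](C)(C)C(C)(C)C)cc1O[Si](C)(C)C(C)(C)C | intermediate
10 | geranyl bromide, (2E)-1-bromo-3,7-dimethylocta-2,6-diene | CC(C)=CCC/C(C)=C/CBr | starting material
11 | [5-bromo-2,4-bis(tert-butyldimethylsilyloxy)phenyl]lithium (not isolated) | [Li]c1cc(Br)c(O[Si](C)(C)C(C)(C)C)cc1O[Si](C)(C)C(C)(C)C | intermediate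
12 | [5-bromo-2,4-bis(tert-butyldimethylsilyloxy)phenyl]copper (not isolated) | [Cu]c1cc(Br)c(O[Si](C)(C)C(C)(C)C)cc1O[Si](C)(C)C(C)(C)C | intermediate
13 | 1-bromo-2,4-bis(tert-butyldimethylsilyloxy)-5-[(2E)-3,7-dimethylocta-2,6-dien-1-yl]benzene | CC(C)=CCC/C(C)=C/Cc1cc(Br)c(O[Si](C)(C)C(C)(C)C)cc1O[Si](C)(C)C(C)(C)C | intermediate
14 | 2-bromo-5-(tert-butyldimethylsilyloxy)-4-[(2E)-3,7-dimethylocta-2,6-dien-1-yl]phenol | CC(C)=CCC/C(C)=C/Cc1cc(Br)c(O)cc1O[Si](C)(C)C(C)(C)C | intermediate
15 | lithium 5-(tert-butyldimethylsilyloxy)-4-[(2E)-3,7-dimethylocta-2,6-dien-1-yl]-2-lithiophenolate (not isolated) | CC(C)=CCC/C(C)=C/Cc1cc([Li])c(O[Li])cc1O[Si](C)(C)C(C)(C)C | intermediate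
16 | rac-5-(tert-butyldimethylsilyloxy)-2-{2-[2-(1,3-dioxolan-2-yl)-5-(triisopropylsilyloxy)phenoxy]-1-hydroxyethyl}-4-[(2E)-3,7-dimethylocta-2,6-dien-1-yl]phenol | CC(C)=CCC/C(C)=C/Cc1cc(C(O)COc2cc(O[Si](C(C)C)(C(C)C)C(C)C)ccc2C3OCCO3)c(O)cc1O[Si](C)(C)C(C)(C)C | intermediate
17 | rac-5-(tert-butyldimethylsilyloxy)-2-{2-[2-(1,3-dioxolan-2-yl)-5-(triisopropylsilyloxy)phenoxy]-1-(4-methylbenzenesulfonyl)ethyl}-4-[(2E)-3,7-dimethylocta-2,6-dien-1-yl]phenol (not isolated) | CC(C)=CCC/C(C)=C/Cc1cc(C(COc2cc(O[Si](C(C)C)(C(C)C)C(C)C)ccc2C3OCCO3)S(=O)(=O)c4ccc(C)cc4)c(O)cc1O[Si](C)(C)C(C)(C)C | intermediate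
18 | rac-2-{2-[4-(tert-butyldimethylsilyloxy)-5-[(2E)-3,7-dimethylocta-2,6-dien-1-yl]-2-hydroxyphenyl]-2-(4-methylbenzenesulfonyl)ethoxy}-4-(triisopropylsilyloxy)benzaldehyde | CC(C)=CCC/C(C)=C/Cc1cc(C(COc2cc(O[Si](C(C)C)(C(C)C)C(C)C)ccc2C=O)S(=O)(=O)c3ccc(C)cc3)c(O)cc1O[Si](C)(C)C(C)(C)C | intermediate
19 | 2-{2-[4-(tert-butyldimethylsilyloxy)-3-[(2E)-3,7-dimethylocta-2,6-dien-1-yl]-6-oxocyclohexa-2,4-dien-1-ylidene]ethoxy}-4-(triisopropylsilyloxy)benzaldehyde (ortho-quinone methide, exocyclic geometry not fixed, not isolated) | O=C1C=C(O[Si](C)(C)C(C)(C)C)C(C/C=C(\C)CCC=C(C)C)=CC1=CCOc2cc(O[Si](C(C)C)(C(C)C)C(C)C)ccc2C=O | intermediate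
20 | (3R)-3-[4-(tert-butyldimethylsilyloxy)-5-[(2E)-3,7-dimethylocta-2,6-dien-1-yl]-2-hydroxyphenyl]-7-(triisopropylsilyloxy)-2,3-dihydro-4H-chromen-4-one | CC(C)=CCC/C(C)=C/Cc1cc([C@@H]2COc3cc(O[Si](C(C)C)(C(C)C)C(C)C)ccc3C2=O)c(O)cc1O[Si](C)(C)C(C)(C)C | intermediate
21 | (3R)-3-{5-[(2E)-3,7-dimethylocta-2,6-dien-1-yl]-2,4-dihydroxyphenyl}-7-hydroxy-2,3-dihydro-4H-chromen-4-one (CNP0142504.1) | CC(C)=CCC/C(C)=C/Cc1cc([C@@H]2COc3cc(O)ccc3C2=O)c(O)cc1O | target

Total step count: 11.
Longest linear sequence: 8 steps (1 → 2 → 4 → 5 → 7 → 16 → 18 → 20 → 21; the ring-B branch 8 → 9 → 13 → 14 joins at step 8).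

Steps most likely to fail

Step 10. The closure may suffer from poor face selectivity, from loss of the quinone methide to tautomerisation or oligomerisation before the acyl anion captures it, or from base-mediated epimerisation at C3. The fallback takes ring C ready-made and attaches the aryl group by known chemistry, setting out from aryl bromide 13. Commercial 7-hydroxychroman-4-one is silylated (TIPSCl, imidazole) to 7-(triisopropylsilyloxy)chroman-4-one F1. Palladium-catalysed ketone α-arylation of F1 with 13 (Pd2(dba)3, XPhos, LiHMDS, toluene, 60 °C) should give rac-3-[2,4-bis(tert-butyldimethylsilyloxy)-5-geranylphenyl]-7-(triisopropylsilyloxy)-2,3-dihydro-4H-chromen-4-one F2. Chromatography on a chiral stationary phase should then deliver (3R)-3-[2,4-bis(tert-butyldimethylsilyloxy)-5-geranylphenyl]-7-(triisopropylsilyloxy)-2,3-dihydro-4H-chromen-4-one F3, the 3S fraction being racemised with DBU and resubmitted. Buffered fluoride as in step 11 removes all three silyl groups, and the route is rejoined at target 21.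

Step 7. The two aryl silyl ethers of 13 may not be told apart well enough, or cleavage may run on to the resorcinol. The fallback leaves the differentiation to the neighbouring carbinol and sets out from 13. Bromine–lithium exchange (t-BuLi, Et2O, −78 °C) and addition to aldehyde 7 with a cold quench should give rac-1-[2,4-bis(tert-butyldimethylsilyloxy)-5-geranylphenyl]-2-[2-(1,3-dioxolan-2-yl)-5-(triisopropylsilyloxy)phenoxy]ethan-1-ol F4. Sodium hydride in THF at 0 °C converts it into the alkoxide, which takes over the silyl group of the adjacent phenolic oxygen (1,5 O→O silyl shift toward the more stable phenoxide). This should give rac-5-(tert-butyldimethylsilyloxy)-2-{1-(tert-butyldimethylsilyloxy)-2-[2-(1,3-dioxolan-2-yl)-5-(triisopropylsilyloxy)phenoxy]ethyl}-4-geranylphenol F5. p-Toluenesulfinic acid in wet CH2Cl2, as in step 9, exchanges the benzylic silyloxy group for the sulfonyl group and opens the acetal, and the route is rejoined at sulfone 18.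

Step 8. The dianion may be protonated by the enolisable, hydrate-prone aldehyde instead of adding to it, which returns debrominated phenol. The fallback makes the C1′–C bond by electrophilic substitution of a magnesium phenoxide and sets out from 14. The dilithiated species is quenched with methanol to give 3-(tert-butyldimethylsilyloxy)-4-geranylphenol F6. Its bromomagnesium phenoxide (EtMgBr, CH2Cl2–toluene, rt) should undergo ortho-specific hydroxyalkylation with aldehyde 7 at the free position para to the silyloxy group, the position between the two oxygens being shielded. The route is rejoined at diol 16.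

Further compounds
F1 | step 10 | 7-(triisopropylsilyloxy)-2,3-dihydro-4H-chromen-4-one | O=C1CCOc2cc(O[Si](C(C)C)(C(C)C)C(C)C)ccc12
F2 | step 10 | rac-3-[2,4-bis(tert-butyldimethylsilyloxy)-5-[(2E)-3,7-dimethylocta-2,6-dien-1-yl]phenyl]-7-(triisopropylsilyloxy)-2,3-dihydro-4H-chromen-4-one | CC(C)=CCC/C(C)=C/Cc1cc(C2COc3cc(O[Si](C(C)C)(C(C)C)C(C)C)ccc3C2=O)c(O[Si](C)(C)C(C)(C)C)cc1O[Si](C)(C)C(C)(C)C
F3 | step 10 | (3R)-3-[2,4-bis(tert-butyldimethylsilyloxy)-5-[(2E)-3,7-dimethylocta-2,6-dien-1-yl]phenyl]-7-(triisopropylsilyloxy)-2,3-dihydro-4H-chromen-4-one | CC(C)=CCC/C(C)=C/Cc1cc([C@@H]2COc3cc(O[Si](C(C)C)(C(C)C)C(C)C)ccc3C2=O)c(O[Si](C)(C)C(C)(C)C)cc1O[Si](C)(C)C(C)(C)C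
F4 | step 7 | rac-1-[2,4-bis(tert-butyldimethylsilyloxy)-5-[(2E)-3,7-dimethylocta-2,6-dien-1-yl]phenyl]-2-[2-(1,3-dioxolan-2-yl)-5-(triisopropylsilyloxy)phenoxy]ethan-1-ol | CC(C)=CCC/C(C)=C/Cc1cc(C(O)COc2cc(O[Si](C(C)C)(C(C)C)C(C)C)ccc2C3OCCO3)c(O[Si](C)(C)C(C)(C)C)cc1O[Si](C)(C)C(C)(C)C
F5 | step 7 | rac-5-(tert-butyldimethylsilyloxy)-2-{1-(tert-butyldimethylsilyloxy)-2-[2-(1,3-dioxolan-2-yl)-5-(triisopropylsilyloxy)phenoxy]ethyl}-4-[(2E)-3,7-dimethylocta-2,6-dien-1-yl]phenol | CC(C)=CCC/C(C)=C/Cc1cc(C(O[Si](C)(C)C(C)(C)C)COc2cc(O[Si](C(C)C)(C(C)C)C(C)C)ccc2C3OCCO3)c(O)cc1O[Si](C)(C)C(C)(C)C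
F6 | step 8 | 3-(tert-butyldimethylsilyloxy)-4-[(2E)-3,7-dimethylocta-2,6-dien-1-yl]phenol | CC(C)=CCC/C(C)=C/Cc1ccc(O)cc1O[Si](C)(C)C(C)(C)C
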